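**Assumption:** 2-(triphenylphosphoranylidene)butanal (4) is taken as a purchasable reagent; if not stocked it is one step from propyltriphenylphosphonium bromide (n-BuLi, then ethyl formate). C1–C12 below refers to the linear chain (C1 = future CO2H carbon, C12 = PhCH=).

## Retrosynthetic overview

1. Spiculoic acid B ⇐ Pinnick oxidation of the bicyclic aldehyde ⇐ one intramolecular Diels–Alder (IMDA) of a linear (2E,4Z,6S,7E,9E,11E)-pentaenal. Both rings form in this step (cyclohexene by the [4+2], cyclopentene from the tether; new bonds C3–C7 and C2–C10), and four stereocentres are set from C6.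
2. Pentaenal ⇐ C3–C4 Negishi coupling of a (Z)-vinyl iodide with the alkenylalane from propargyl alcohol/Me3Al (C1–C3 plus the 2-methyl).
3. (Z)-Vinyl iodide (C4=C5) ⇐ Stork–Zhao iodo-olefination of an α-methyl trienal.
4. Triene (C7–C12) ⇐ two formyl-ylide Wittig homologations and a benzyl Horner–Wadsworth–Emmons (HWE) reaction on the Roche aldehyde.
5. The only imported stereocentre (C6) ⇐ (R)-Roche ester.

## Route

**Step 1**
Reactants: 1, methyl (R)-3-hydroxy-2-methylpropanoate
Product: 2, methyl (R)-3-[(tert-butyldimethylsilyl)oxy]-2-methylpropanoate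
Conditions: TBSCl, imidazole, CH2Cl2, 0 °C → rt
Reagents that add atoms: TBSCl, CC(C)(C)[Si](C)(C)Cl
Why: Standard silylation of the primary alcohol; the stereocentre is not touched.

**Step 2**
Reactants: 2
Product: 3, (R)-3-[(tert-butyldimethylsilyl)oxy]-2-methylpropanal
Conditions: DIBAL-H (1.1 equiv), CH2Cl2, −78 °C; Rochelle salt work-up; used crude
Reagents that add atoms: none
Why: Partial ester reduction via the stable aluminium hemiacetal at −78 °C gives the aldehyde without base, so the α-stereocentre is kept.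

**Step 3**
Reactants: 3; 4, 2-(triphenylphosphoranylidene)butanal
Product: 5, (2E,4S)-5-[(tert-butyldimethylsilyl)oxy]-2-ethyl-4-methylpent-2-enal
Conditions: 4 (1.2 equiv), toluene, 90 °C
Reagents that add atoms: 4, CCC(C=O)=P(c1ccccc1)(c1ccccc1)c1ccccc1
Why: Wittig reaction with a stabilised, non-basic formyl ylide gives the (E)-2-ethyl enal (C7=C8), and the less electrophilic enal product resists a second addition at this temperature.

**Step 4**
Reactants: 5; 4
Product: 6, (2E,4E,6S)-7-[(tert-butyldimethylsilyl)oxy]-2,4-diethyl-6-methylhepta-2,4-dienal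
Conditions: 4 (2 equiv), toluene, 110 °C
Reagents that add atoms: 4, CCC(C=O)=P(c1ccccc1)(c1ccccc1)c1ccccc1
Why: A second stabilised-ylide Wittig on the enal (hence the higher temperature) sets C9=C10 as E; C6 is now only a γ-position and is not at risk under neutral conditions.

**Step 5**
Reactants: 6; 7, diethyl benzylphosphonate
Product: 8, tert-butyl{[(2S,3E,5E,7E)-4,6-diethyl-2-methyl-8-phenylocta-3,5,7-trien-1-yl]oxy}dimethylsilane
Conditions: 7, KOt-Bu, THF, 0 °C; then 6, 0 °C → rt
Reagents that add atoms: 7, CCOP(=O)(Cc1ccccc1)OCC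
Why: HWE olefination with a benzylphosphonate anion gives the (E)-styrene (C11=C12); carbonyl addition is much faster than ε-deprotonation.

**Step 6**
Reactants: 8
Product: 9, (2S,3E,5E,7E)-4,6-diethyl-2-methyl-8-phenylocta-3,5,7-trien-1-ol
Conditions: TBAF, THF, 0 °C → rt
Reagents that add atoms: none
Why: Fluoride desilylation; the triene and stereocentre are inert.

**Step 7**
Reactants: 9
Product: 10, (2S,3E,5E,7E)-4,6-diethyl-2-methyl-8-phenylocta-3,5,7-trienal
Conditions: Dess–Martin periodinane, NaHCO3, CH2Cl2, 0 °C; filtered and used at once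
Reagents that add atoms: none
Why: Buffered Dess–Martin oxidation is neutral and fast, which limits epimerisation or conjugation of the α-methyl-β,γ-unsaturated aldehyde.

**Step 8**
Reactants: 10; 11, n-propyltriphenylphosphonium bromide
Product: 12, [(1E,3E,5E,7S,8Z)-3,5-diethyl-9-iodo-7-methylundeca-1,3,5,8-tetraen-1-yl]benzene
Conditions: 11, n-BuLi, THF, rt; I2, −78 °C; NaHMDS, −20 °C; then 10, −78 °C
Reagents that add atoms: 11, CCC[P+](c1ccccc1)(c1ccccc1)c1ccccc1.[Br-]; iodine, II
Why: Stork–Zhao–Wittig iodo-olefination proceeds through the kinetic cis-oxaphosphetane, placing iodine cis to the chain, so C4=C5 is Z; fast addition at −78 °C outcompetes enolisation.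

**Step 9**
Reactants: 12; 13, propargyl alcohol
Product: 14, (2E,4Z,6S,7E,9E,11E)-4,8,10-triethyl-2,6-dimethyl-12-phenyldodeca-2,4,7,9,11-pentaen-1-ol
Conditions: 13, Me3Al, Cp2ZrCl2 (cat.), (CH2Cl)2, 0 °C → rt; evaporate; then 12, ZnCl2, Pd(PPh3)4 (5 mol %), THF, rt
Reagents that add atoms: 13, C#CCO; trimethylaluminium, C[Al](C)C
Why: Negishi Zr-catalysed syn-methylalumination puts Me on the internal carbon and Al on the terminal carbon (cis), and Pd/Zn cross-coupling retains both alkene geometries, giving the 2E,4Z-diene.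

**Step 10**
Reactants: 14
Product: 15, (2E,4Z,6S,7E,9E,11E)-4,8,10-triethyl-2,6-dimethyl-12-phenyldodeca-2,4,7,9,11-pentaenal
Conditions: MnO2, CH2Cl2, rt; filtered and used directly
Reagents that add atoms: none
Why: MnO2 oxidises only the allylic primary alcohol and does not isomerise the alkenes.

**Step 11**
Reactants: 15
Product: 16, (1R,3aR,4R,5S,7aS)-3,5,7-triethyl-1,4-dimethyl-5-[(E)-2-phenylethenyl]-3a,4,5,7a-tetrahydro-1H-indene-4-carbaldehyde
Conditions: toluene (5 mM), BHT, 80 °C
Reagents that add atoms: none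
Why: Thermal IMDA of the C7–C10 diene with the C2=C3 enal through the CHO-endo, tether-exo transition state gives the trans ring fusion. A(1,3) strain with the C8 ethyl holds C6–H in the diene plane, so the dienophile adds anti to the C6 methyl. The E-dienophile and E,E-diene geometries fix the two quaternary centres (CHO cis to styryl).

**Step 12**
Reactants: 16
Product: 17, spiculoic acid B, (1R,3aR,4R,5S,7aS)-3,5,7-triethyl-1,4-dimethyl-5-[(E)-2-phenylethenyl]-3a,4,5,7a-tetrahydro-1H-indene-4-carboxylic acid
Conditions: NaClO2, NaH2PO4, 2-methyl-2-butene, t-BuOH/H2O, rt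
Reagents that add atoms: sodium chlorite, [Na+].[O-]Cl=O
Why: Pinnick oxidation converts the non-enolisable neopentyl aldehyde to the acid without epimerisation, with the scavenger protecting the alkenes from HOCl.

## Compound list

1 | methyl (R)-3-hydroxy-2-methylpropanoate (Roche ester) | COC(=O)[C@H](C)CO | starting material
2 | methyl (R)-3-[(tert-butyldimethylsilyl)oxy]-2-methylpropanoate | COC(=O)[C@H](C)CO[Si](C)(C)C(C)(C)C | intermediate
3 | (R)-3-[(tert-butyldimethylsilyl)oxy]-2-methylpropanal | O=C[C@H](C)CO[Si](C)(C)C(C)(C)C | intermediate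
4 | 2-(triphenylphosphoranylidene)butanal | CCC(C=O)=P(c1ccccc1)(c1ccccc1)c1ccccc1 | starting material
5 | (2E,4S)-5-[(tert-butyldimethylsilyl)oxy]-2-ethyl-4-methylpent-2-enal | O=C/C(CC)=C/[C@H](C)CO[Si](C)(C)C(C)(C)C | intermediate
6 | (2E,4E,6S)-7-[(tert-butyldimethylsilyl)oxy]-2,4-diethyl-6-methylhepta-2,4-dienal | O=C/C(CC)=C/C(CC)=C/[C@H](C)CO[Si](C)(C)C(C)(C)C | intermediate
7 | diethyl benzylphosphonate | CCOP(=O)(Cc1ccccc1)OCC | starting material
8 | tert-butyl{[(2S,3E,5E,7E)-4,6-diethyl-2-methyl-8-phenylocta-3,5,7-trien-1-yl]oxy}dimethylsilane | c1ccccc1/C=C/C(CC)=C/C(CC)=C/[C@H](C)CO[Si](C)(C)C(C)(C)C | intermediate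
9 | (2S,3E,5E,7E)-4,6-diethyl-2-methyl-8-phenylocta-3,5,7-trien-1-ol | c1ccccc1/C=C/C(CC)=C/C(CC)=C/[C@H](C)CO | intermediate
10 | (2S,3E,5E,7E)-4,6-diethyl-2-methyl-8-phenylocta-3,5,7-trienal | c1ccccc1/C=C/C(CC)=C/C(CC)=C/[C@H](C)C=O | intermediate
11 | n-propyltriphenylphosphonium bromide | CCC[P+](c1ccccc1)(c1ccccc1)c1ccccc1.[Br-] | starting material
12 | [(1E,3E,5E,7S,8Z)-3,5-diethyl-9-iodo-7-methylundeca-1,3,5,8-tetraen-1-yl]benzene | c1ccccc1/C=C/C(CC)=C/C(CC)=C/[C@H](C)/C=C(\I)CC | intermediate
13 | propargyl alcohol | C#CCO | starting material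
14 | (2E,4Z,6S,7E,9E,11E)-4,8,10-triethyl-2,6-dimethyl-12-phenyldodeca-2,4,7,9,11-pentaen-1-ol | c1ccccc1/C=C/C(CC)=C/C(CC)=C/[C@H](C)/C=C(CC)\C=C(C)\CO | intermediate
15 | (2E,4Z,6S,7E,9E,11E)-4,8,10-triethyl-2,6-dimethyl-12-phenyldodeca-2,4,7,9,11-pentaenal | c1ccccc1/C=C/C(CC)=C/C(CC)=C/[C@H](C)/C=C(CC)\C=C(C)\C=O | intermediate
16 | (1R,3aR,4R,5S,7aS)-3,5,7-triethyl-1,4-dimethyl-5-[(E)-2-phenylethenyl]-3a,4,5,7a-tetrahydro-1H-indene-4-carbaldehyde | CCC1=C[C@@](/C=C/c2ccccc2)(CC)[C@](C)(C=O)[C@H]2C(CC)=C[C@@H](C)[C@H]12 | intermediate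
17 | spiculoic acid B | CCC1=C[C@@](/C=C/c2ccccc2)(CC)[C@](C)(C(=O)O)[C@H]2C(CC)=C[C@@H](C)[C@H]12 | target

## Summary

Total step count: 12. Longest linear sequence: 12 (fully linear from 1).

Steps most likely to fail, each with a fallback:

1. **Step 8 (Stork–Zhao on aldehyde 10).** Risks are modest yield and Z/E ratio, and base-induced epimerisation or conjugation of the β,γ-unsaturated aldehyde. Fallback: reverse the order of chain building. Do the iodo-olefination first on the robust (S)-TBS Roche aldehyde (from the enantiomeric Roche ester), then unmask and oxidise the other terminus and grow the triene with the same Wittig/Wittig/HWE sequence, so the basic ylide never meets an α-vinyl aldehyde.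

2. **Step 11 (IMDA).** It forms two adjacent quaternary centres, and endo/exo or facial selectivity may be incomplete. Fallback: change the cyclisation substrate to a spiculoic-acid-A-type tether with a C4 ketone (saturated C5), which gives a doubly activated dienophile. After cycloaddition, install the ring alkene and ethyl group via the C4 enol triflate and Pd-catalysed ethylation with Et2Zn.

3. **Step 9 (one-pot carboalumination/Negishi coupling).** Risks are competing methyl transfer from residual Me3Al and low conversion of the hindered (Z)-iodide. Fallback: replace the cross-coupling with olefination. Pd-catalysed formylation of 12 (CO, Bu3SnH) gives the (Z)-2-ethyl enal, and Wittig reaction with commercial Ph3P=C(Me)CHO then leads directly to pentaenal 15.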